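**Numbering used throughout:** 1 4-allyl-2,6-dimethoxyphenol; 2 diethyl bromomalonate; 3 aryloxymalonate; 4 prochiral diol; 5 vinyl acetate; 6 (S)-monoacetate; 7 (R)-aldehyde; 8 5-bromo-1,2,3-trimethoxybenzene; 9 aryl Grignard reagent; 10 target.

## Analysis of the target

The target 10 is an acyclic 8-O-4' neolignan built on a three-carbon chain C7–C8–C9, in which C7 is a benzylic carbinol carrying ring A (3,4,5-trimethoxyphenyl), C8 carries the oxygen of ring B (4-allyl-2,6-dimethoxyphenyl) and C9 is an acetoxymethyl group. The only rings are the two arenes, and both can be bought fully substituted, so the work lies in the chain. C7 and C8 are adjacent stereocentres, both R, which is the threo (syn) relationship between the hydroxyl and the aryloxy group. The sensitive points are the primary acetate next to a free secondary alcohol (acyl migration, loss under base), the terminal allyl group (it rules out hydrogenolysis and can move into conjugation), and the electron-rich benzylic alcohol, which can ionise under acid and lose the C7 configuration. The hard part is the C8–O ether to a phenol oxygen flanked by two methoxy groups, on a secondary carbon of defined configuration, together with the need to acylate O9 alone among three neighbouring oxygens. The strategy rests on the fact that C8 bears the ring B oxygen and two oxygenated one-carbon arms: with ring A removed from C7 both arms are CH2OH, and the diol 4 has a mirror plane through C8. Acetylating one arm selectively therefore creates the C8 stereocentre and places the natural acetate on C9 in the same operation.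

## Retrosynthetic reasoning

**10 to 7 and 9.** The C7–C1 (ring A) bond is cut. Ring A is the only carbon substituent whose removal leaves C7 as a carbonyl directly beside the C8 ether oxygen, so a chelate between the two oxygens can pass the C8 configuration on to C7. The forward reaction has to add the aryl Grignard reagent 9 to aldehyde 7 faster than to the acetate, and from the face that the chelate exposes.

**7 to 6.** This is an adjustment of oxidation level at the future C7. The forward oxidation of monoacetate 6 must stop at the aldehyde and must not enolise it, because C8 is then alpha to a carbonyl and beta to an acetate.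

**6 to 4 and 5.** The O9–acetyl bond is cut. Removing the acetyl group from 6 returns diol 4, in which the two CH2OH arms are enantiotopic, so the whole problem of the C8 configuration becomes a choice between two identical groups. A lipase makes that choice with vinyl acetate 5 as acyl donor. What is gained is a stereocentre without a chiral reagent or auxiliary, and an acetate that is the target's own and not a protecting group.

**4 to 3.** Both primary alcohols of 4 are taken back to the esters of malonate 3. The forward step is a double ester reduction that leaves the aryl ether and the allyl group alone.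

**3 to 1 and 2.** The C8–O (ring B) bond is cut here and not later. The di-ortho-substituted phenol 1 is a poor partner for substitution at an unactivated secondary carbon, but the carbon of bromomalonate 2 is activated by two esters and is not stereogenic, so the hindered ether is made by a plain alkylation with no stereochemical demand. The allyl group arrives with commercial 1.

**9 to 8.** The carbon–metal bond is cut; insertion of the metal into the C–Br bond of aryl bromide 8 supplies ring A as a nucleophile.

## Alternatives that were turned down

Alternative 1: arylation of a dihydroxylation-derived triol at O8.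
- Disconnection: the O–C4' bond between the C8 oxygen and ring B.
- Forward key step: the free C8 hydroxyl of the silylene-protected triol (4R,5R)-2,2-di-tert-butyl-4-(3,4,5-trimethoxyphenyl)-1,3,2-dioxasilinan-5-ol A1 is coupled with 5-allyl-2-bromo-1,3-dimethoxybenzene A2. The catalyst is Pd2(dba)3 (a zerovalent palladium source) with a bulky biaryl di-tert-butylphosphine and Cs2CO3. The product is the aryl ether (4R,5R)-5-(4-allyl-2,6-dimethoxyphenoxy)-2,2-di-tert-butyl-4-(3,4,5-trimethoxyphenyl)-1,3,2-dioxasilinane A3.
- For: both stereocentres of A1 come from one asymmetric dihydroxylation of an E-alkene, so the threo relationship follows from syn addition and the absolute sense from the ligand. The C8–O bond is never broken on the way to A3, so retention is certain. On stereochemical security this plan is stronger than the chosen one, which relies on an enzyme for C8 and on substrate control for C7.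
- Against: the bromine of A2 sits between two methoxy groups on an electron-rich ring, so oxidative addition is slow. The resulting hindered aryl–palladium alkoxide has a beta hydrogen at C8, so beta-hydride elimination competes with the C–O reductive elimination that leads to A3. A palladium hydride can also move the allyl double bond into conjugation, and the terminal alkene can enter Heck chemistry. A2 has to be made, and the silylene of A3 must still be removed and the primary hydroxyl acetylated selectively.
- Comparison: the route through A3 is longer, and its risk sits in a metal-catalysed etherification at the edge of its scope. The chosen route forms the same hindered ether in its first step by alkylation of 1 at a malonate carbon, and spends its risk on a room-temperature enzymatic step that touches no sensitive group.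

Alternative 2: chelation-controlled Grignard addition to a silyl-protected aldehyde.
- Disconnection: the C7–C1 (ring A) bond.
- Forward key step: reagent 9 adds to (R)-2-(4-allyl-2,6-dimethoxyphenoxy)-3-(tert-butyldiphenylsilyloxy)propanal A4 through a magnesium chelate to give (1R,2R)-2-(4-allyl-2,6-dimethoxyphenoxy)-3-(tert-butyldiphenylsilyloxy)-1-(3,4,5-trimethoxyphenyl)propan-1-ol A5.
- For: this is the same bond construction with which the chosen route ends, but on a substrate without an ester. There is no second electrophile, no second carbonyl to compete for magnesium, and no good leaving group beta to the aldehyde. The addition that gives A5 is more secure than step 6 of the chosen route.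
- Against: the plan does not say where the C8 configuration of A4 comes from. A4 has to be made enantiopure, which needs a desymmetrisation or a chiral-pool start plus protecting-group exchanges. After the addition, A5 still has to be desilylated and acetylated at the primary hydroxyl alone.
- Comparison: the chosen route lets one enzymatic step create C8 and install the acetate, so three steps lead from diol 4 to the target where this plan needs about twice as many. The price is the chemoselectivity demanded in step 6. The sequence through A4 and A5 is kept in reserve as a fallback.

Alternative 3: biomimetic oxidative cross-coupling.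
- Disconnection: the C8–O (ring B) and C7–O bonds, both made in one step.
- Forward key step: Ag2O oxidises (E)-3-(4-hydroxy-3,5-dimethoxyphenyl)allyl acetate A6 and phenol 1 to phenoxyl radicals. These couple between C8 and the ring B oxygen, and water adds to C7 of the quinone methide. The product is threo-2-(4-allyl-2,6-dimethoxyphenoxy)-3-hydroxy-3-(4-hydroxy-3,5-dimethoxyphenyl)propyl acetate A7, and methylation of the ring A phenol of A7 would finish the synthesis.
- For: it is by far the shortest plan, it follows the biosynthesis, and the acetate is present from the start in A6. On step count it is stronger than the chosen route.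
- Against: the radicals couple with no chiral influence, so A7 is racemic. Water can add to either face of the quinone methide, so the erythro isomer forms as well. A6 also couples with itself (C8–C8 and C8–O modes), and 1 has benzylic hydrogens through which it is oxidised to its own quinone methide. The single enantiomer would have to be resolved out of a minor component of a complex mixture.
- Comparison: the chosen route is longer than the one through A7 but controls both the absolute and the relative configuration.

Key step: step 3

Assumption: Burkholderia cepacia lipase is taken to acylate the pro-S hydroxymethyl arm of diol 4, as Pseudomonas-type lipases do with 2-O-benzylglycerol; if the other arm is preferred, the hydrolytic fallback below supplies the same monoacetate 6.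

## Route

Step 1
Reactants: 1 4-allyl-2,6-dimethoxyphenol; 2 diethyl bromomalonate
Product: 3 diethyl 2-(4-allyl-2,6-dimethoxyphenoxy)malonate
Conditions: K2CO3, acetone, reflux
Reagents that add atoms: none
Why: Williamson O-alkylation (SN2); the bromide is activated by two esters and the phenoxide of 1 can only react at oxygen because both ortho positions and the para position are substituted. K2CO3 is too weak a base to move the allyl double bond.

Step 2
Reactants: 3 diethyl 2-(4-allyl-2,6-dimethoxyphenoxy)malonate
Product: 4 2-(4-allyl-2,6-dimethoxyphenoxy)propane-1,3-diol
Conditions: LiAlH4, THF, 0 °C to rt (3 added to the hydride); then H2O, aq. NaOH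
Reagents that add atoms: none
Why: LiAlH4 reduction of both esters to primary alcohols; aryl ethers and an isolated terminal alkene are inert to the hydride, and adding 3 to excess hydride at 0 °C keeps reduction ahead of enolisation. The product is achiral, with a mirror plane through C8.

Step 3
Reactants: 4 2-(4-allyl-2,6-dimethoxyphenoxy)propane-1,3-diol; 5 vinyl acetate
Product: 6 (S)-2-(4-allyl-2,6-dimethoxyphenoxy)-3-hydroxypropyl acetate
Conditions: Burkholderia cepacia lipase (Amano PS, immobilised), vinyl acetate (5 equiv), t-BuOMe, 25 °C; run until 4 is consumed and a little diacetate has appeared; filter, concentrate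
Reagents that add atoms: none
Why: The catalytic serine of the lipase is acetylated by 5, and the vinyl alcohol released tautomerises to acetaldehyde, so the acyl transfer cannot run backwards. Diol 4 then binds to the acetyl-enzyme with its aryloxy group in the large hydrophobic pocket, which leaves only one of the two enantiotopic CH2OH arms within reach of the acyl-serine; its oxygen attacks, the O9–acetyl bond forms and C8 becomes a stereocentre. The closest known reaction type is the lipase-mediated monoacylation of 2-O-benzylglycerol and other 2-substituted propane-1,3-diols with vinyl esters; by analogy the pro-S arm should be acylated, which gives (S)-6 and corresponds to 8R in the target. No ring is closed. The C8 configuration is controlled by the chiral active site alone, since the substrate has a mirror plane. The step needs selectivity between two identical groups and between mono- and diacylation: the second acylation is slower and preferentially consumes the minor enantiomer of the monoacetate, whose free arm is the one the enzyme prefers, so allowing a small amount of diacetate to form should raise the enantiomeric purity of 6. The neutral medium and removal of the enzyme by filtration avoid the 1,3-acetyl shift between the two arms, which would racemise 6; the enantiomeric purity is to be checked by chiral HPLC before going on.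

Step 4
Reactants: 6 (S)-2-(4-allyl-2,6-dimethoxyphenoxy)-3-hydroxypropyl acetate
Product: 7 (R)-2-(4-allyl-2,6-dimethoxyphenoxy)-3-oxopropyl acetate
Conditions: Dess–Martin periodinane, CH2Cl2, 0 °C to rt; dilution with Et2O/pentane, filtration through a short silica pad; used crude at once
Reagents that add atoms: none
Why: Dess–Martin oxidation of a primary alcohol stops at the aldehyde and runs without base, so the C8 hydrogen (now alpha to the carbonyl) and the beta acetate are not exposed to enolising conditions. No new stereocentre is formed; the change of descriptor from S to R only reflects the new priority of the oxidised arm.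

Step 5
Reactants: 8 5-bromo-1,2,3-trimethoxybenzene
Product: 9 (3,4,5-trimethoxyphenyl)magnesium bromide (titrated THF solution)
Conditions: Mg turnings, I2 (cat.), THF, 40 °C
Reagents that add atoms: magnesium, [Mg]
Why: Grignard formation by insertion of magnesium into the aryl C–Br bond; the methoxy groups are inert and the reagent is used as its solution.

Step 6
Reactants: 7 (R)-2-(4-allyl-2,6-dimethoxyphenoxy)-3-oxopropyl acetate; 9 (3,4,5-trimethoxyphenyl)magnesium bromide
Product: 10 (2R,3R)-2-(4-allyl-2,6-dimethoxyphenoxy)-3-hydroxy-3-(3,4,5-trimethoxyphenyl)propyl acetate
Conditions: 7, MgBr2·OEt2, CH2Cl2, −78 °C; then 9 (1.2 equiv, THF), −78 °C; sat. aq. NH4Cl at −78 °C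
Reagents that add atoms: none
Why: Grignard addition under Cram chelation control: magnesium binds the aldehyde oxygen and the C8 aryl ether oxygen in a five-membered chelate that holds the C8 hydrogen on one face of the carbonyl and the CH2OAc group on the other, and ring A is delivered to the face next to the hydrogen, which from the (R)-aldehyde gives 7R, syn to the aryloxy group. At −78 °C with a small excess of 9 an aldehyde reacts far faster than an acetate, and the cold quench keeps the magnesium alkoxide from drawing the acetyl group over to O7.

## Compound list

1 | 4-allyl-2,6-dimethoxyphenol | C=CCc1cc(OC)c(O)c(OC)c1 | starting material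
2 | diethyl bromomalonate | CCOC(=O)C(Br)C(=O)OCC | starting material
3 | diethyl 2-(4-allyl-2,6-dimethoxyphenoxy)malonate | C=CCc1cc(OC)c(OC(C(=O)OCC)C(=O)OCC)c(OC)c1 | intermediate
4 | 2-(4-allyl-2,6-dimethoxyphenoxy)propane-1,3-diol | C=CCc1cc(OC)c(OC(CO)CO)c(OC)c1 | intermediate
5 | vinyl acetate | C=COC(C)=O | starting material
6 | (S)-2-(4-allyl-2,6-dimethoxyphenoxy)-3-hydroxypropyl acetate | C=CCc1cc(OC)c(O[C@H](COC(C)=O)CO)c(OC)c1 | intermediate
7 | (R)-2-(4-allyl-2,6-dimethoxyphenoxy)-3-oxopropyl acetate | C=CCc1cc(OC)c(O[C@H](COC(C)=O)C=O)c(OC)c1 | intermediate
8 | 5-bromo-1,2,3-trimethoxybenzene | COc1cc(Br)cc(OC)c1OC | starting material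
9 | (3,4,5-trimethoxyphenyl)magnesium bromide | COc1cc([Mg]Br)cc(OC)c1OC | intermediate
10 | (2R,3R)-2-(4-allyl-2,6-dimethoxyphenoxy)-3-hydroxy-3-(3,4,5-trimethoxyphenyl)propyl acetate | C=CCc1cc(OC)c(O[C@H](COC(C)=O)[C@H](O)c2cc(OC)c(OC)c(OC)c2)c(OC)c1 | target

## Step count and least certain steps

Total: 6 steps. Longest linear sequence: 5 steps (1 to 3 to 4 to 6 to 7 to 10); the Grignard reagent 9 is a one-step branch.

**Step 3 (key step).** The most likely failure is incomplete discrimination between the two hydroxymethyl arms, or a preference for the other arm. The di-ortho-substituted aryloxy group is bulkier than the benzyl ethers on which the analogy rests and may sit differently in the pocket. A slow 1,3-acetyl shift during work-up would also erode the enantiomeric purity.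

The fallback sets out from diol 4 and switches from acyl transfer to hydrolysis. Both hydroxyls are acetylated (Ac2O, pyridine) to 2-(4-allyl-2,6-dimethoxyphenoxy)propane-1,3-diyl diacetate F1. One enantiotopic ester of F1 is then hydrolysed with the same lipase in NaH2PO4/Na2HPO4 buffer (pH 7) with t-BuOMe as co-solvent. The enzyme keeps its preference for the same arm in both directions, so hydrolysis leaves the acetate on the arm that acylation leaves free. If the acylation has the unwanted sense, the hydrolysis therefore returns to the route at 6. If the acylation has the wanted sense but too little selectivity, the hydrolysis gives the antipode (R)-2-(4-allyl-2,6-dimethoxyphenoxy)-3-hydroxypropyl acetate F2, which reaches 10 by the relay described under step 4.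

**Step 6.** The most likely failure concerns the acetyl group: partial addition of the reagent to the ester, or transfer of the acetyl group from O9 to O7 within the magnesium alkoxide. The acetate carbonyl may also compete with the ether oxygen for magnesium and lower the facial selectivity at C7.

The fallback sets out from 7 and 9 and returns at 10. The addition is run as in step 6 without trying to preserve the ester. The crude product is stirred with K2CO3 in MeOH at 0 °C, so that all acetylated material converges on (1R,2R)-2-(4-allyl-2,6-dimethoxyphenoxy)-1-(3,4,5-trimethoxyphenyl)propane-1,3-diol F3, and any C7 epimer is removed by chromatography at this stage. The primary hydroxyl of F3 is then acetylated alone, with vinyl acetate 5 and the lipase of step 3 (or AcCl, 2,4,6-collidine, CH2Cl2, −78 °C), which gives 10. If chelation itself proves weak, the ester-free aldehyde of the relay under step 4 removes the competing binding site.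

**Step 4.** The most likely failure is enolisation of the aldehyde on contact with base or silica or on standing, which erodes the C8 configuration, and loss of the beta acetate by an E1cB pathway.

The fallback carries the C9 oxygen through as a silyl ether; it sets out from diol 4 through F1 and F2 and returns at 10. The antipodal monoacetate F2 has its free hydroxyl on the arm that is to become C9. Silylation of that hydroxyl (t-BuPh2SiCl, imidazole, CH2Cl2) should give (S)-2-(4-allyl-2,6-dimethoxyphenoxy)-3-(tert-butyldiphenylsilyloxy)propyl acetate F4. Methanolysis of the acetate (K2CO3, MeOH, 0 °C) should then give (S)-2-(4-allyl-2,6-dimethoxyphenoxy)-3-(tert-butyldiphenylsilyloxy)propan-1-ol F5. Dess–Martin oxidation should give (R)-2-(4-allyl-2,6-dimethoxyphenoxy)-3-(tert-butyldiphenylsilyloxy)propanal F6, the same compound as A4, whose beta substituent is a poor leaving group. Addition of 9 under the conditions of step 6 should give (1R,2R)-2-(4-allyl-2,6-dimethoxyphenoxy)-3-(tert-butyldiphenylsilyloxy)-1-(3,4,5-trimethoxyphenyl)propan-1-ol F7, the same compound as A5. Desilylation with Bu4NF/AcOH in THF should give diol F3, and the primary-selective acetylation described under step 6 then gives 10.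

**Step 2.** The most likely failure is deprotonation of the malonate C–H (flanked by two esters and an aryloxy group) by the hydride, so that part of the material is held as an enolate and is reduced incompletely or expels the aryloxide.

The fallback sets out from phenol 1 and returns at 4. A Mitsunobu reaction of 1 with commercial cis-2-phenyl-1,3-dioxan-5-ol (PPh3, diisopropyl azodicarboxylate, THF) should give, with inversion at the carbinol carbon, trans-5-(4-allyl-2,6-dimethoxyphenoxy)-2-phenyl-1,3-dioxane F8. Hydrolysis of the acetal (80% aq. AcOH, 50 °C) then gives 4; the allyl group and the aryl ethers tolerate these conditions, and the ring configuration of F8 is of no consequence because 4 is achiral.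

## Further compounds

F1 | step 3 | 2-(4-allyl-2,6-dimethoxyphenoxy)propane-1,3-diyl diacetate | C=CCc1cc(OC)c(OC(COC(C)=O)COC(C)=O)c(OC)c1
F2 | step 3 | (R)-2-(4-allyl-2,6-dimethoxyphenoxy)-3-hydroxypropyl acetate | C=CCc1cc(OC)c(O[C@@H](COC(C)=O)CO)c(OC)c1
F3 | step 6 | (1R,2R)-2-(4-allyl-2,6-dimethoxyphenoxy)-1-(3,4,5-trimethoxyphenyl)propane-1,3-diol | C=CCc1cc(OC)c(O[C@H](CO)[C@H](O)c2cc(OC)c(OC)c(OC)c2)c(OC)c1
F4 | step 4 | (S)-2-(4-allyl-2,6-dimethoxyphenoxy)-3-(tert-butyldiphenylsilyloxy)propyl acetate | C=CCc1cc(OC)c(O[C@@H](COC(C)=O)CO[Si](c2ccccc2)(c2ccccc2)C(C)(C)C)c(OC)c1
F5 | step 4 | (S)-2-(4-allyl-2,6-dimethoxyphenoxy)-3-(tert-butyldiphenylsilyloxy)propan-1-ol | C=CCc1cc(OC)c(O[C@@H](CO)CO[Si](c2ccccc2)(c2ccccc2)C(C)(C)C)c(OC)c1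
F6 | step 4 | (R)-2-(4-allyl-2,6-dimethoxyphenoxy)-3-(tert-butyldiphenylsilyloxy)propanal | C=CCc1cc(OC)c(O[C@H](CO[Si](c2ccccc2)(c2ccccc2)C(C)(C)C)C=O)c(OC)c1
F7 | step 4 | (1R,2R)-2-(4-allyl-2,6-dimethoxyphenoxy)-3-(tert-butyldiphenylsilyloxy)-1-(3,4,5-trimethoxyphenyl)propan-1-ol | C=CCc1cc(OC)c(O[C@H](CO[Si](c2ccccc2)(c2ccccc2)C(C)(C)C)[C@H](O)c2cc(OC)c(OC)c(OC)c2)c(OC)c1
F8 | step 2 | trans-5-(4-allyl-2,6-dimethoxyphenoxy)-2-phenyl-1,3-dioxane | C=CCc1cc(OC)c(O[C@H]2CO[C@H](c3ccccc3)OC2)c(OC)c1
A1 | alternative 1 | (4R,5R)-2,2-di-tert-butyl-4-(3,4,5-trimethoxyphenyl)-1,3,2-dioxasilinan-5-ol | O[C@@H]1CO[Si](C(C)(C)C)(C(C)(C)C)O[C@@H]1c2cc(OC)c(OC)c(OC)c2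
A2 | alternative 1 | 5-allyl-2-bromo-1,3-dimethoxybenzene | C=CCc1cc(OC)c(Br)c(OC)c1
A3 | alternative 1 | (4R,5R)-5-(4-allyl-2,6-dimethoxyphenoxy)-2,2-di-tert-butyl-4-(3,4,5-trimethoxyphenyl)-1,3,2-dioxasilinane | C=CCc1cc(OC)c(O[C@@H]2CO[Si](C(C)(C)C)(C(C)(C)C)O[C@@H]2c3cc(OC)c(OC)c(OC)c3)c(OC)c1
A4 | alternative 2 | (R)-2-(4-allyl-2,6-dimethoxyphenoxy)-3-(tert-butyldiphenylsilyloxy)propanal | C=CCc1cc(OC)c(O[C@H](CO[Si](c2ccccc2)(c2ccccc2)C(C)(C)C)C=O)c(OC)c1
A5 | alternative 2 | (1R,2R)-2-(4-allyl-2,6-dimethoxyphenoxy)-3-(tert-butyldiphenylsilyloxy)-1-(3,4,5-trimethoxyphenyl)propan-1-ol | C=CCc1cc(OC)c(O[C@H](CO[Si](c2ccccc2)(c2ccccc2)C(C)(C)C)[C@H](O)c2cc(OC)c(OC)c(OC)c2)c(OC)c1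
A6 | alternative 3 | (E)-3-(4-hydroxy-3,5-dimethoxyphenyl)allyl acetate (sinapyl acetate) | CC(=O)OC/C=C/c1cc(OC)c(O)c(OC)c1
A7 | alternative 3 | threo-2-(4-allyl-2,6-dimethoxyphenoxy)-3-hydroxy-3-(4-hydroxy-3,5-dimethoxyphenyl)propyl acetate (racemic, formed with the erythro isomer; the 2R,3R enantiomer is drawn) | C=CCc1cc(OC)c(O[C@H](COC(C)=O)[C@H](O)c2cc(OC)c(O)c(OC)c2)c(OC)c1
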